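Ring B (the quinone) is numbered C1′(=O), C2′(OMe), C3′(OMe), C4′(=O), C5′ (bearing chroman C3), C6′(H). The synthesis rests on disconnecting C2′–C3′. Stripping the C2′ methyl and the C1′ oxygen exposes a 2-methoxyresorcinol in which the C2′ and C4′ oxygens are 1,3-related across methoxylated C3′, the imprint of a Claisen-type fold. In one operation, base closes an open-chain δ-keto enoate: the methoxyacetyl carbanion (C3′) attacks the ester carbon (C2′) and the ring aromatises. The precursor is a methoxymethyl ketone/acrylate ester hung on the preformed (S)-chroman (rings A and C), itself made by Stobbe condensation and asymmetric hydrogenation.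

Key step: step 8

Remark: 2-bromo-3,4,5-trimethoxybenzaldehyde, dimethyl succinate, methoxyacetyl chloride and methyl propiolate are taken as catalogue compounds.

Step 1
Reactants: 1 2-bromo-3,4,5-trimethoxybenzaldehyde; 2 dimethyl succinate
Product: 3 (3E)-4-(2-bromo-3,4,5-trimethoxyphenyl)-3-(methoxycarbonyl)but-3-enoic acid
Conditions: NaOMe (1.2 equiv), MeOH, reflux; then 2 M HCl
Reagents that add atoms: none
Why: Stobbe condensation (aldol addition, lactonisation to the paraconic ester, E1cB ring opening) should give the (E)-alkylidene succinate half-ester, whose free CH2CO2H arm is the future C5′ with a temporary carboxyl activator.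

Step 2
Reactants: 3
Product: 4 (3S)-4-(2-bromo-3,4,5-trimethoxyphenyl)-3-(methoxycarbonyl)butanoic acid
Conditions: [Rh(cod)((R,R)-Et-DuPHOS)]BF4 (0.5 mol%), H2 (5 bar), NaOMe (0.1 equiv), MeOH, rt
Reagents that add atoms: none
Why: Rhodium-catalysed asymmetric hydrogenation of a β-aryl itaconate half-ester, in which chelation of alkene and carboxylate to the chiral bisphosphine–rhodium centre fixes the face of H2 delivery; the (R,R)-ligand is the antipode expected, by analogy with other itaconate half-esters, to set the future chroman C3 as (S) (the (S,S)-ligand is used if the first run shows the opposite sense).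

Step 3
Reactants: 4
Product: 6 (4S)-4-(2-bromo-3,4,5-trimethoxybenzyl)oxolan-2-one, via hydroxy acid 5 (not isolated)
Conditions: LiBH4 (2.5 equiv), THF, 0 °C to rt; then 2 M HCl, rt
Reagents that add atoms: none
Why: Chemoselective borohydride reduction (the acid is at once an inert lithium carboxylate, the methyl ester is reduced) followed by acid-induced γ-lactonisation should give a crystalline lactone without touching the stereocentre.

Step 4
Reactants: 6
Product: 9 allyl 2-[(3S)-6,7,8-trimethoxychroman-3-yl]acetate, via potassium hydroxy-carboxylate 7 (not isolated), via potassium chromanylacetate 8 (not isolated)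
Conditions: KOH (1.05 equiv), MeOH–H2O, rt, evaporate; CuI (10 mol%), 3,4,7,8-tetramethyl-1,10-phenanthroline (20 mol%), Cs2CO3 (2 equiv), DMF, 110 °C; then allyl bromide (1.5 equiv), rt
Reagents that add atoms: potassium hydroxide [K+].[OH-]; allyl bromide C=CCBr
Why: Saponification frees the primary alcohol while the carboxylate cannot relactonise, copper-catalysed Ullmann-type intramolecular O-arylation closes ring C (6-exo), and carboxylate alkylation in the same pot installs the removable allyl ester.

Step 5
Reactants: 9; 10 methoxyacetyl chloride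
Product: 11 allyl 4-methoxy-3-oxo-2-[(3S)-6,7,8-trimethoxychroman-3-yl]butanoate (C2 epimers, partly enolised)
Conditions: LiN(SiMe3)2 (2.2 equiv), THF, −78 °C; then 10, −78 to −40 °C; sat. NH4Cl
Reagents that add atoms: none
Why: Crossed Claisen C-acylation of the ester lithium enolate, in which the second equivalent of base deprotonates the β-keto ester as it forms so that acylation stops after one acyl group; the chroman stereocentre is β to the ester and not acidic.

Step 6
Reactants: 11; 12 methyl propiolate
Product: 13 5-allyl 1-methyl (2E)-4-(methoxyacetyl)-4-[(3S)-6,7,8-trimethoxychroman-3-yl]pent-2-enedioate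
Conditions: Cs2CO3 (0.2 equiv), 12 (1.3 equiv), MeCN, 0 °C to rt
Reagents that add atoms: none
Why: Base-catalysed Michael addition of the doubly activated carbon (future C5′) to the alkynoate; the new quaternary centre forms as a mixture, which is irrelevant because it becomes planar in steps 7 and 8.

Step 7
Reactants: 13
Product: 15 methyl (2E)-6-methoxy-5-oxo-4-[(3S)-6,7,8-trimethoxychroman-3-yl]hex-2-enoate, via β-keto acid 14 (not isolated)
Conditions: Pd(PPh3)4 (5 mol%), HCO2H (2 equiv), Et3N (2.5 equiv), THF, rt to 40 °C
Reagents that add atoms: none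
Why: Tsuji–Trost-type deallylation (zerovalent palladium ionises the allyl ester, formate reduces the allyl unit) and spontaneous decarboxylation of the β-keto acid under neutral conditions avoid retro-Claisen cleavage; any 3-enoate isomer of 15 converges in step 8.

Step 8
Reactants: 15
Product: 17 2-methoxy-4-[(3S)-6,7,8-trimethoxychroman-3-yl]benzene-1,3-diol, via cyclohexenedione 16 (not isolated)
Conditions: NaOMe (3 equiv), MeOH, argon, 65 °C; then 1 M HCl
Reagents that add atoms: none
Why: Methoxide equilibrates 15 through its dienolate (C5′–H is α to the ketone and γ to the enoate) to the (Z)-β,γ-unsaturated ketone tautomer, whose methoxyacetyl enolate carbon C3′ attacks the ester carbonyl C2′; loss of methoxide gives 16, which enolises at once to the resorcinolate of 17. The closest known reaction type is the intramolecular Claisen (Dieckmann-type) condensation of δ-keto esters to cyclohexane-1,3-diones, here run on a substrate already at the aromatic oxidation level, as in Claisen-mode polyketide folding. Ring B closes by a 6-(enolendo)-exo-trig attack. No stereocentre is created (sp3 C3′ of 16 disappears on aromatisation) and the chroman C3–H, β to the ketone and not conjugated to any carbonyl, cannot epimerise. The step needs C- rather than O-acylation and a cis arrangement of the ketone and ester arms: O-acylation gives only the 2-pyranone, which methoxide reopens, the geometrical and positional alkene isomers interconvert through the dienolate, the ester is the only carbonyl within reach of C3′ in a six-membered transition state, and aromatisation makes the C–C closure the irreversible exit.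

Step 9
Reactants: 17
Product: 18 2-hydroxy-3-methoxy-5-[(3S)-6,7,8-trimethoxychroman-3-yl]cyclohexa-2,5-diene-1,4-dione
Conditions: (KSO3)2NO (Fremy's salt, 2.5 equiv), KH2PO4 buffer (pH 6), acetone–H2O, 0 °C to rt; acidify
Reagents that add atoms: potassium nitrosodisulfonate [K+].[K+].[O]N(S(=O)(=O)[O-])S(=O)(=O)[O-]
Why: Teuber oxidation: the phenoxyl radical is trapped by a second nitroxyl at C1′, the only free position para to a hydroxyl, and loss of imidodisulfonate gives the p-quinone; attack ortho to the other hydroxyl would give the tautomeric hydroxy-o-quinone, so both modes converge on 18, and the non-phenolic ring A is not oxidised.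

Step 10
Reactants: 18
Product: 19 abruquinone B
Conditions: MeI (5 equiv), Ag2O (1.5 equiv), CHCl3, rt, dark
Reagents that add atoms: iodomethane CI
Why: O-Methylation of the acidic hydroxyquinone (a vinylogous carboxylic acid) at C2′–OH under neutral silver oxide conditions, which avoid base-induced epimerisation of the quinone-activated C3–H and cycloaddition of diazoalkanes to the quinone.

Compound list
1 | 2-bromo-3,4,5-trimethoxybenzaldehyde | O=Cc1cc(OC)c(OC)c(OC)c1Br | starting material
2 | dimethyl succinate | COC(=O)CCC(=O)OC | starting material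
3 | (3E)-4-(2-bromo-3,4,5-trimethoxyphenyl)-3-(methoxycarbonyl)but-3-enoic acid | OC(=O)C/C(C(=O)OC)=C\c1cc(OC)c(OC)c(OC)c1Br | intermediate
4 | (3S)-4-(2-bromo-3,4,5-trimethoxyphenyl)-3-(methoxycarbonyl)butanoic acid | OC(=O)C[C@H](Cc1cc(OC)c(OC)c(OC)c1Br)C(=O)OC | intermediate
5 | (3S)-4-(2-bromo-3,4,5-trimethoxyphenyl)-3-(hydroxymethyl)butanoic acid (not isolated) | OC(=O)C[C@H](Cc1cc(OC)c(OC)c(OC)c1Br)CO | intermediate
6 | (4S)-4-(2-bromo-3,4,5-trimethoxybenzyl)oxolan-2-one | O=C1C[C@H](Cc2cc(OC)c(OC)c(OC)c2Br)CO1 | intermediate
7 | potassium (3S)-4-(2-bromo-3,4,5-trimethoxyphenyl)-3-(hydroxymethyl)butanoate (not isolated) | [K+].[O-]C(=O)C[C@H](Cc1cc(OC)c(OC)c(OC)c1Br)CO | intermediate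
8 | potassium 2-[(3S)-6,7,8-trimethoxychroman-3-yl]acetate (not isolated) | [K+].[O-]C(=O)C[C@H]1COc2c(cc(OC)c(OC)c2OC)C1 | intermediate
9 | allyl 2-[(3S)-6,7,8-trimethoxychroman-3-yl]acetate | C=CCOC(=O)C[C@H]1COc2c(cc(OC)c(OC)c2OC)C1 | intermediate
10 | methoxyacetyl chloride | COCC(=O)Cl | starting material
11 | allyl 4-methoxy-3-oxo-2-[(3S)-6,7,8-trimethoxychroman-3-yl]butanoate (C2 epimers) | C=CCOC(=O)C(C(=O)COC)[C@H]1COc2c(cc(OC)c(OC)c2OC)C1 | intermediate
12 | methyl propiolate | C#CC(=O)OC | starting material
13 | 5-allyl 1-methyl (2E)-4-(methoxyacetyl)-4-[(3S)-6,7,8-trimethoxychroman-3-yl]pent-2-enedioate (C4 epimers) | C=CCOC(=O)C(/C=C/C(=O)OC)(C(=O)COC)[C@H]1COc2c(cc(OC)c(OC)c2OC)C1 | intermediate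
14 | (3E)-5-methoxy-2-(methoxyacetyl)-5-oxo-2-[(3S)-6,7,8-trimethoxychroman-3-yl]pent-3-enoic acid (not isolated) | OC(=O)C(/C=C/C(=O)OC)(C(=O)COC)[C@H]1COc2c(cc(OC)c(OC)c2OC)C1 | intermediate
15 | methyl (2E)-6-methoxy-5-oxo-4-[(3S)-6,7,8-trimethoxychroman-3-yl]hex-2-enoate (C4 epimers) | COCC(=O)C(/C=C/C(=O)OC)[C@H]1COc2c(cc(OC)c(OC)c2OC)C1 | intermediate
16 | 2-methoxy-4-[(3S)-6,7,8-trimethoxychroman-3-yl]cyclohex-4-ene-1,3-dione (not isolated) | COC1C(=O)CC=C([C@H]2COc3c(cc(OC)c(OC)c3OC)C2)C1=O | intermediate
17 | 2-methoxy-4-[(3S)-6,7,8-trimethoxychroman-3-yl]benzene-1,3-diol | COc1c(O)ccc([C@H]2COc3c(cc(OC)c(OC)c3OC)C2)c1O | intermediate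
18 | 2-hydroxy-3-methoxy-5-[(3S)-6,7,8-trimethoxychroman-3-yl]cyclohexa-2,5-diene-1,4-dione | COC1=C(O)C(=O)C=C([C@H]2COc3c(cc(OC)c(OC)c3OC)C2)C1=O | intermediate
19 | abruquinone B, 2,3-dimethoxy-5-[(3S)-6,7,8-trimethoxychroman-3-yl]cyclohexa-2,5-diene-1,4-dione | COC1=C(OC)C(=O)C([C@H]2COc3c(cc(OC)c(OC)c3OC)C2)=CC1=O | target

Total step count: 10. Longest linear sequence: 10 steps (1 to 19).

Steps most likely to fail

Step 4. The copper-catalysed O-arylation may stall on the electron-rich, doubly ortho-substituted aryl bromide, lose bromine by reduction, or be slowed by carboxylate binding to copper. The fallback changes the pyran C–O bond formation from aryl C–O coupling to alkyl C–O substitution. It sets out from 6: palladium-catalysed hydroxylation of the aryl bromide (Pd2(dba)3, tBuXPhos, KOH, dioxane–H2O, 100 °C; then HCl) should give the phenol lactone F1. Heating F1 with K2CO3 in DMF (120 °C) lets the phenoxide open the lactone at its CH2–O carbon (6-exo-tet SN2, alkyl–oxygen cleavage), which gives carboxylate 8 directly. Allyl bromide in the same pot then gives 9, where the route is rejoined.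

Step 6. The hindered, fully substituted enolate may add through oxygen (enol ether formation) or not add at all to the alkynoate. The fallback replaces the alkyne acceptor by an alkene acceptor and introduces the double bond afterwards. It sets out from 11: Michael addition to methyl 2-chloroacrylate (Cs2CO3 cat., MeCN, rt), which can only give a C-adduct, should give the chloro diester F2. Dehydrochlorination with DBU (CH2Cl2, rt) then gives 13, where the route is rejoined.

Step 8. The reactive ketone enolate is only a minor tautomer of the resting dienolate, so the closure may be slow and lose out to intermolecular Michael oligomerisation or to accumulation of the 2-pyranone. The fallback closes the same C2′–C3′ bond at the dihydro level, where no dienolate exists, and restores the aromatic oxidation level afterwards. It sets out from 15: hydrogenation of the alkene (H2, Pd/C, EtOAc, rt) should give the saturated keto ester F3. Plain Dieckmann-type Claisen cyclisation (NaOMe, MeOH, reflux; then HCl) gives the cyclohexane-1,3-dione F4. Aerobic palladium-catalysed dehydrogenation (Pd(O2CCF3)2, 2-(dimethylamino)pyridine, TsOH, O2, DMSO, 80 °C) then gives 17, where the route is rejoined.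

Further compounds
F1 | step 4 | (4S)-4-(2-hydroxy-3,4,5-trimethoxybenzyl)oxolan-2-one | O=C1C[C@H](Cc2cc(OC)c(OC)c(OC)c2O)CO1
F2 | step 6 | 5-allyl 1-methyl 2-chloro-4-(methoxyacetyl)-4-[(3S)-6,7,8-trimethoxychroman-3-yl]pentanedioate | C=CCOC(=O)C(CC(Cl)C(=O)OC)(C(=O)COC)[C@H]1COc2c(cc(OC)c(OC)c2OC)C1
F3 | step 8 | methyl 6-methoxy-5-oxo-4-[(3S)-6,7,8-trimethoxychroman-3-yl]hexanoate | COCC(=O)C(CCC(=O)OC)[C@H]1COc2c(cc(OC)c(OC)c2OC)C1
F4 | step 8 | 2-methoxy-4-[(3S)-6,7,8-trimethoxychroman-3-yl]cyclohexane-1,3-dione | COC1C(=O)CCC([C@H]2COc3c(cc(OC)c(OC)c3OC)C2)C1=O
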